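At early times I treated the flask as one first exchange, with the starting complex losing one leaving ligand to the incoming ligand. The runs and the question were these.

the same everywhere: starting complex 20 mM
- south-east: incoming ligand 7.1 mM; run made earlier
- east: incoming ligand 660 mM; run made earlier
- theta: incoming ligand 6.00 mM; time 30 min
- alpha: incoming ligand 20.0 mM; time 30 min
- zeta: incoming ligand 50.0 mM; time 30 min
- beta: incoming ligand 150 mM; time 30 min
- gamma: incoming ligand 500 mM; time 30 min

| run | time / min | complex with one exchanged / % | starting complex / % |
|---|---|---|---|
| south-east | 6.00 | 2.4 | 96.5 |
| south-east | 12.0 | 3.4 | 94.3 |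
| south-east | 20.0 | 4.5 | 93.4 |
| south-east | 25.0 | 5.0 | 91.7 |
| south-east | 30.0 | 4.9 | 91.3 |
| east | 2.50 | 42.2 | 28.6 |
| east | 5.00 | 43.1 | 14.0 |
| east | 8.00 | 37.0 | 8.1 |
| east | 15.0 | 26.2 | 4.0 |
| east | 30.0 | 16.8 | 2.6 |

(standard deviation of a reading: 0.3 percentage points)

- what is said of leaving ligand includes idle adduct
- steps that have been proposed: starting complex + incoming ligand -> leaving ligand + complex with one exchanged; complex with one exchanged + incoming ligand -> leaving ligand + complex with two exchanged; complex with two exchanged + incoming ligand -> leaving ligand + complex with three exchanged; incoming ligand <-> dormant form; leaving ligand + starting complex <-> idle adduct; incoming ligand -> decomposed reagent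
- "hardly changes" means that all values lie within two and a half points (for a concentration: within two and a half percent of the largest)

- amount of complex with one exchanged at the end, in percent of the starting complex charged for theta, alpha, zeta, beta, gamma, in this order
- the shape of the row from first to last (falls all the way / falls, then rises / rises all the way / rises, then falls / hardly changes)

I used a dose τ, the first exchange constant times the time integral of the incoming ligand, which is the pseudo-first-order clock of this flask. My zero of the scale was the statistical case: 3 equal sites, so the second exchange runs at 0.667 of the first. The one-exchanged complex then follows 3(exp(−2τ/3) − exp(−τ)), which peaks at τ = 3ln(3/2) = 1.22, at a height of 44.4%.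

The two extreme flasks bracket this. In the south-east run, with little ligand, the dose stayed small and 4.9% of one-exchanged complex gave a dose per mM charged of 0.00708 mM⁻¹. In the east run, with ligand in large excess, the starting complex fell at 0.501 min⁻¹ early but 0.0287 min⁻¹ late, so the apparent dose grew ever more slowly. Its readings passed through 43.1%, close to the statistical height, and then fell.

If the dose grows in step with the charge, the row should turn at the turning charge, the peak dose divided by the dose per mM: 172 mM. The east starting complex gives a dose per mM charged of 0.00553 mM⁻¹ and a turn at 221 mM. Either way the turn lies above beta's charge and below gamma's, so I expected a rise and then a fall, with 44.1% at beta and 19.6% at gamma.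

The forecast gave 4.1%, 11.5%, 23%, 37% and 31%, with the shape rises, then falls, expecting the “yield to rise to a maximum near 150–250 mM”; its value at beta is lower than my figure and its value at gamma is higher than mine.

The flask gave 4.58%, 13.8%, 27.9%, 43.8% and 25.0%: rises, then falls.

    starting complex + incoming ligand → leaving ligand + complex with one exchanged (k = 0.0110 M⁻¹ s⁻¹)
    complex with one exchanged + incoming ligand → leaving ligand + complex with two exchanged (k = 0.00470 M⁻¹ s⁻¹)
    complex with two exchanged + incoming ligand → leaving ligand + complex with three exchanged (k = 0.0230 M⁻¹ s⁻¹)
    incoming ligand ⇌ dormant form (K = 2.20, k = 1.70 × 10⁻⁴ s⁻¹)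
    leaving ligand + starting complex ⇌ idle adduct, settled at all times (K = 57.0 M⁻¹)
    incoming ligand → decomposed reagent (k = 8.50 × 10⁻⁴ s⁻¹)

The row turned at 170 mM, against my turning charge of 172 mM. Beta's charge was 0.873 of that turning charge, and my reckoned dose of 1.06 for beta gives 34.6% of the starting complex unexchanged. Beta ended with 22% unbound and 17.4% as idle adduct, together 39.4%.

(The data are simulated with made-up constants; noise was put on by code.)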